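**Retrosynthetic overview**

1. The hydrogen sulfate is traced back to a 5,4'-di-O-benzyl flavonol whose only free hydroxyl is the 3-OH: sulfation, then one hydrogenolysis of both benzyl ethers and proton exchange.
2. The flavonol comes from a 2-aryl-3-nitro-2H-chromene by alkaline peroxide oxidation; the nitro group is a masked C3 oxygen and C4–H becomes the C4 carbonyl.
3. Feature used: in ring C (O1, C2, C3, C4, C4a, C8a) the heteroatom-bearing C3 lies between C2 (bonded to O1 and to aryl ring B) and C4 (bonded to C4a of ring A). This O1–C2(Ar)–C3(X)–C4 array maps onto a phenol oxygen, the β- and α-carbons of a β-nitrostyrene and an aldehyde carbon.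
4. Key disconnection: O1–C2 (oxa-Michael) and C3–C4 (Henry, then dehydration) in one amine-mediated operation. Ring C is the only ring formed; it closes onto preformed ring A, and ring B arrives with the nitroalkene.
5. Ring A partner: 2,4,6-trihydroxybenzaldehyde by 4-O-methylation and mono-O-benzylation. Ring B partner: O-benzylvanillin and nitromethane.

Key step: step 4

Assumption: the target is drawn as the free hydrogen sulfate; since aryl hydrogen sulfates hydrolyse under acid catalysis, the sulfate is carried as its triethylammonium salt and the acid form is released only in the last operation, cold, and freeze-dried at once.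

**Step 1**
Reactants: 1 2,4,6-trihydroxybenzaldehyde
Product: 2 2,6-dihydroxy-4-methoxybenzaldehyde
Conditions: Me2SO4 (1.0 equiv), K2CO3 (1.0 equiv), acetone, 0 °C to rt
Reagents that add atoms: dimethyl sulfate, COS(=O)(=O)OC
Why: Williamson O-methylation under acidity control: the 4-hydroxyl, para to the formyl group, is the most acidic and least shielded, whereas the 2- and 6-hydroxyls flank the carbonyl and are engaged with it in hydrogen bonding, so one equivalent of base and of dimethyl sulfate should methylate O-4 first.

**Step 2**
Reactants: 2 2,6-dihydroxy-4-methoxybenzaldehyde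
Product: 3 2-benzyloxy-6-hydroxy-4-methoxybenzaldehyde
Conditions: BnBr (1.05 equiv), K2CO3 (1.1 equiv), acetone, 50 °C
Reagents that add atoms: benzyl bromide, BrCc1ccccc1
Why: Williamson O-benzylation of one of two equivalent hydroxyls; once the first ether is in place the remaining hydroxyl is locked in a strong hydrogen bond to the formyl oxygen and is poorly nucleophilic, so the reaction should stop at the monoether.

**Step 3**
Reactants: 4 4-benzyloxy-3-methoxybenzaldehyde (O-benzylvanillin); 5 nitromethane
Product: 7 1-benzyloxy-2-methoxy-4-[(E)-2-nitrovinyl]benzene, via nitroaldol adduct 6 (not isolated)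
Conditions: NH4OAc (0.5 equiv), AcOH, 100 °C; 5 (5 equiv)
Reagents that add atoms: none
Why: Henry (nitroaldol) condensation: the ammonium acetate buffer promotes addition of the nitronate to the aldehyde and dehydration of adduct 6, and the conjugated E-nitroalkene is the thermodynamically preferred geometry.

**Step 4**
Reactants: 3 2-benzyloxy-6-hydroxy-4-methoxybenzaldehyde; 7 1-benzyloxy-2-methoxy-4-[(E)-2-nitrovinyl]benzene
Product: 10 5-benzyloxy-2-(4-benzyloxy-3-methoxyphenyl)-7-methoxy-3-nitro-2H-chromene (racemic), via oxa-Michael adduct 8 (not isolated), via nitrochromanol 9 (not isolated)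
Conditions: DABCO (0.5 equiv), MeCN (1 M), 60 °C; 7 (1.3 equiv)
Reagents that add atoms: none
Why: DABCO deprotonates the single free phenol of 3, the phenoxide adds to the benzylic β-carbon of nitroalkene 7 (oxa-Michael, O1–C2) to give the nitronate of 8, this attacks the adjacent formyl group (intramolecular Henry reaction, C3–C4) to give 9, and E1cB loss of water installs the conjugated C3=C4 bond. The closest known reaction is the amine-mediated oxa-Michael/Henry/dehydration domino of salicylaldehydes with β-nitrostyrenes to 2-aryl-3-nitro-2H-chromenes, applied here to an electron-rich pair of partners. Ring C closes in the C–C bond-forming event as a 6-exo-trig attack of the nitronate carbon on the exocyclic C=O. C2 is the only stereocentre that survives and is formed without any controlling element, so 10 is racemic; this is accepted because C2 becomes sp2 in step 5, and the C3 and C4 centres of 9 disappear on dehydration. The selectivity required is regiochemical (aryl on C2, nitro on C3) and is secured by the polarity of the nitroalkene and by the presence of one free hydroxyl only. The reversible oxa-Michael step is drained by the irreversible dehydration, in which the 5-benzyloxy and 7-methoxy donors should assist departure of hydroxide from C4.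

**Step 5**
Reactants: 10 5-benzyloxy-2-(4-benzyloxy-3-methoxyphenyl)-7-methoxy-3-nitro-2H-chromene
Product: 13 5-benzyloxy-2-(4-benzyloxy-3-methoxyphenyl)-3-hydroxy-7-methoxy-4H-chromen-4-one, via nitro-epoxide 11 (not isolated), via ketol 12 (not isolated)
Conditions: 30% aq H2O2 (excess), 2 M aq NaOH, MeOH–THF, 0 °C to rt; then sat. aq NH4Cl
Reagents that add atoms: hydrogen peroxide, OO; sodium hydroxide (aqueous, source of the C4 oxygen), [Na+].[OH-]
Why: This is the known alkaline hydrogen peroxide conversion of 2-aryl-3-nitro-2H-chromenes into flavonols: Weitz–Scheffer epoxidation of the nitroalkene by hydroperoxide gives 11, hydroxide opens it at benzylic C4 with expulsion of nitrite from C3 to a ketol that settles through its ene-diol as 12, and 12 is dehydrogenated by the alkaline peroxide as in the last stage of the Algar–Flynn–Oyamada reaction, which makes C2 sp2 and removes the only stereocentre.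

**Step 6**
Reactants: 13 5-benzyloxy-2-(4-benzyloxy-3-methoxyphenyl)-3-hydroxy-7-methoxy-4H-chromen-4-one
Product: 14 triethylammonium 5-benzyloxy-2-(4-benzyloxy-3-methoxyphenyl)-7-methoxy-4-oxo-4H-chromen-3-yl sulfate
Conditions: SO3·NEt3 (5 equiv), NEt3, DMF, 50 °C
Reagents that add atoms: sulfur trioxide–triethylamine complex, CC[N+](CC)(CC)S(=O)(=O)[O-]
Why: O-Sulfation with an amine–sulfur trioxide complex: the 3-hydroxyl is the only free hydroxyl of 13 and, being an acidic enol, is deprotonated by triethylamine and captured by SO3 to give the sulfate monoester, isolated as its base-stable triethylammonium salt.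

**Step 7**
Reactants: 14 triethylammonium 5-benzyloxy-2-(4-benzyloxy-3-methoxyphenyl)-7-methoxy-4-oxo-4H-chromen-3-yl sulfate
Product: 16 rhamnazin 3-O-sulfate (5-hydroxy-2-(4-hydroxy-3-methoxyphenyl)-7-methoxy-4-oxo-4H-chromen-3-yl hydrogen sulfate), via triethylammonium rhamnazin 3-O-sulfate 15 (not isolated)
Conditions: H2 (1 atm), 10% Pd/C, MeOH–THF, rt; then Dowex 50W-X8 (H+ form), H2O–MeCN, 0 °C, freeze-drying
Reagents that add atoms: none
Why: Catalytic hydrogenolysis of the two benzyl aryl ethers, to which aryl sulfate monoester salts and the chromone C2=C3 bond should be inert under one atmosphere of hydrogen, followed by cation exchange on a sulfonic acid resin that replaces triethylammonium by a proton at 0 °C to limit hydrolysis of the sulfate.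

**Compound list**

1 | 2,4,6-trihydroxybenzaldehyde | O=Cc1c(O)cc(O)cc1O | starting material
2 | 2,6-dihydroxy-4-methoxybenzaldehyde | COc1cc(O)c(C=O)c(O)c1 | intermediate
3 | 2-benzyloxy-6-hydroxy-4-methoxybenzaldehyde | COc1cc(O)c(C=O)c(OCc2ccccc2)c1 | intermediate
4 | 4-benzyloxy-3-methoxybenzaldehyde (O-benzylvanillin) | COc1cc(C=O)ccc1OCc1ccccc1 | starting material
5 | nitromethane | C[N+](=O)[O-] | starting material
6 | 1-(4-benzyloxy-3-methoxyphenyl)-2-nitroethanol (racemic) | COc1cc(C(O)C[N+](=O)[O-])ccc1OCc1ccccc1 | intermediate
7 | 1-benzyloxy-2-methoxy-4-[(E)-2-nitrovinyl]benzene | COc1cc(/C=C/[N+](=O)[O-])ccc1OCc1ccccc1 | intermediate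
8 | 2-benzyloxy-6-[1-(4-benzyloxy-3-methoxyphenyl)-2-nitroethoxy]-4-methoxybenzaldehyde (racemic) | COc1cc(OC(C[N+](=O)[O-])c2ccc(OCc3ccccc3)c(OC)c2)c(C=O)c(OCc2ccccc2)c1 | intermediate
9 | 5-benzyloxy-2-(4-benzyloxy-3-methoxyphenyl)-7-methoxy-3-nitrochroman-4-ol (racemic, mixture of diastereomers) | COc1cc(OCc2ccccc2)c2C(O)C([N+](=O)[O-])C(c3ccc(OCc4ccccc4)c(OC)c3)Oc2c1 | intermediate
10 | 5-benzyloxy-2-(4-benzyloxy-3-methoxyphenyl)-7-methoxy-3-nitro-2H-chromene (racemic) | COc1cc(OCc2ccccc2)c2C=C([N+](=O)[O-])C(c3ccc(OCc4ccccc4)c(OC)c3)Oc2c1 | intermediate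
11 | 5-benzyloxy-2-(4-benzyloxy-3-methoxyphenyl)-3,4-epoxy-7-methoxy-3-nitrochroman (racemic, mixture of diastereomers) | COc1cc(OCc2ccccc2)c2C3OC3([N+](=O)[O-])C(c4ccc(OCc5ccccc5)c(OC)c4)Oc2c1 | intermediate
12 | 5-benzyloxy-2-(4-benzyloxy-3-methoxyphenyl)-3-hydroxy-7-methoxychroman-4-one (racemic, mixture of diastereomers) | COc1cc(OCc2ccccc2)c2C(=O)C(O)C(c3ccc(OCc4ccccc4)c(OC)c3)Oc2c1 | intermediate
13 | 5-benzyloxy-2-(4-benzyloxy-3-methoxyphenyl)-3-hydroxy-7-methoxy-4H-chromen-4-one | COc1cc(OCc2ccccc2)c2c(=O)c(O)c(-c3ccc(OCc4ccccc4)c(OC)c3)oc2c1 | intermediate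
14 | triethylammonium 5-benzyloxy-2-(4-benzyloxy-3-methoxyphenyl)-7-methoxy-4-oxo-4H-chromen-3-yl sulfate | COc1cc(OCc2ccccc2)c2c(=O)c(OS(=O)(=O)[O-])c(-c3ccc(OCc4ccccc4)c(OC)c3)oc2c1.CC[NH+](CC)CC | intermediate
15 | triethylammonium 5-hydroxy-2-(4-hydroxy-3-methoxyphenyl)-7-methoxy-4-oxo-4H-chromen-3-yl sulfate | COc1cc(O)c2c(=O)c(OS(=O)(=O)[O-])c(-c3ccc(O)c(OC)c3)oc2c1.CC[NH+](CC)CC | intermediate
16 | rhamnazin 3-O-sulfate (hydrogen sulfate form) | COc1cc(O)c2c(=O)c(OS(=O)(=O)O)c(-c3ccc(O)c(OC)c3)oc2c1 | target

**Step count**

Total: 7 steps. Longest linear sequence: 6 steps (steps 1, 2, 4, 5, 6, 7); step 3 is the side branch.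

**Steps most likely to fail**

Step 4 (key step). The formyl group of the oxa-Michael adduct is deactivated by three oxygen donors and flanked by the benzyloxy group, so the Henry closure may be slower than the retro-oxa-Michael reaction and than amine-initiated oligomerisation of the nitroalkene. The fallback sets out from 3 (with 7 as partner) and comes back to the route at 10. It adds an activating group to the aldehyde: condensation of 3 with 4-methylbenzenesulfonamide (Si(OEt)4, 160 °C) should give N-[(E)-(2-benzyloxy-6-hydroxy-4-methoxyphenyl)methylidene]-4-methylbenzenesulfonamide F1, a much stronger electrophile. DABCO-mediated oxa-Michael/aza-Henry reaction of this imine with 7 (toluene, rt) should give N-[5-benzyloxy-2-(4-benzyloxy-3-methoxyphenyl)-7-methoxy-3-nitrochroman-4-yl]-4-methylbenzenesulfonamide F2. E1cB elimination of the sulfonamide (K2CO3, MeCN, 60 °C) should then deliver 10.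

Step 5. Under aqueous base the 2H-chromene may isomerise or ring-open by retro-oxa-Michael reaction before it is epoxidised, and the electron-rich flavonolate may be degraded oxidatively by excess alkaline peroxide. The fallback sets out from 10 and comes back at 13, with the three events run as separately controlled operations. Anhydrous nucleophilic epoxidation with tBuOOLi (from tBuOOH and nBuLi, THF, −78 °C) should give 11. Aqueous NaHCO3 on warming should open it with loss of nitrite to the ketol 12, which is isolated. Dehydrogenation of 12 with I2 and KOAc in AcOH at 90 °C should give 13. No compound outside the list is formed (F0).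

Step 1. Methylation of an ortho-hydroxyl and over-methylation may compete, giving mixtures of regioisomeric mono- and diethers that are tedious to separate. The fallback sets out from 1 and comes back at 2. Exhaustive methylation (MeI in excess, K2CO3, DMF, 60 °C) should give 2,4,6-trimethoxybenzaldehyde F3. Treatment with BBr3 (2.2 equiv, CH2Cl2, −78 °C to rt) should then cleave both methyl ethers ortho to the carbonyl through six-membered boron chelates, while the para-methoxyl, which cannot chelate, is kept; this returns 2.

**Further compounds**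

F1 | step 4 | N-[(E)-(2-benzyloxy-6-hydroxy-4-methoxyphenyl)methylidene]-4-methylbenzenesulfonamide | COc1cc(O)c(/C=N/S(=O)(=O)c2ccc(C)cc2)c(OCc2ccccc2)c1
F2 | step 4 | N-[5-benzyloxy-2-(4-benzyloxy-3-methoxyphenyl)-7-methoxy-3-nitrochroman-4-yl]-4-methylbenzenesulfonamide (racemic, mixture of diastereomers) | COc1cc(OCc2ccccc2)c2C(NS(=O)(=O)c3ccc(C)cc3)C([N+](=O)[O-])C(c4ccc(OCc5ccccc5)c(OC)c4)Oc2c1
F0 | step 5 | none | none
F3 | step 1 | 2,4,6-trimethoxybenzaldehyde | COc1cc(OC)c(C=O)c(OC)c1
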